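**Plan**

- Retrosynthesis cuts the O1–C8a aryl ether bond (back to an aryl bromide and a benzylic alcohol), then takes the C2 carbinol back to a ketone, then cuts ring B at C2'–C3' and C6'–C1'.
- Ring B is pentasubstituted in the order C1' (bearing C2), C2'/C3' (two prenyl groups), C4'/C5' (two oxygens), C6' (H). A 1-methoxy-2,3-bis(silyloxy) diene carries C3'–C6' and a prenyl-substituted alkynyl ketone carries C1'–C2' with the ring A chain already attached.
- Forward: ring A is dressed first (O-prenylation and Claisen rearrangement for the 1,1-dimethylallyl group, Heck reaction for the three-carbon chain). Alkynone and diene are made separately, ring B is built by cycloaddition and aromatisation, and the pyran ring C is closed last at O1–C8a.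
- The only stereocentre, C2 (S), is set by asymmetric transfer hydrogenation of the aryl ketone with RuCl[(S,S)-TsDPEN](p-cymene). It is retained because the ring closure forms the aryl–O bond and leaves the carbinol C–O bond untouched.
- All three phenolic oxygens travel as tert-butyldimethylsilyl (TBS) ethers and are freed together by fluoride, so no acid meets the prenyl groups or the benzylic ether.

Key step: step 12

Remark: the propargylic alcohol of step 6 and the cycloadduct of step 12 are racemic and lose their stereocentres in the next operation; the cycloadduct is written as one enantiomer of the cis racemate.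

**Route**

Step 1
Reactants: 1 3-bromo-4-iodophenol; 2 1-bromo-3-methylbut-2-ene (prenyl bromide)
Product: 3 2-bromo-1-iodo-4-[(3-methylbut-2-en-1-yl)oxy]benzene
Conditions: K2CO3, acetone, reflux
Reagents that add atoms: none
Why: Williamson ether synthesis, in which the phenoxide displaces the primary allylic bromide by SN2 and carbonate in acetone favours O- over C-alkylation.

Step 2
Reactants: 3 2-bromo-1-iodo-4-[(3-methylbut-2-en-1-yl)oxy]benzene
Product: 4 5-bromo-4-iodo-2-(2-methylbut-3-en-2-yl)phenol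
Conditions: PhNEt2, 190 °C, sealed tube, argon
Reagents that add atoms: none
Why: Aromatic Claisen rearrangement ([3,3]-sigmatropic shift) bonds the dimethyl-substituted allyl terminus to an ortho carbon and gives the 1,1-dimethylallyl group after tautomerisation; iodine blocks the para position, and the ortho carbon between the oxygen and the iodine-buttressed bromine is far more congested for a tertiary terminus than the open ortho carbon, which should outweigh the small electronic bias of a meta bromine.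

Step 3
Reactants: 4 5-bromo-4-iodo-2-(2-methylbut-3-en-2-yl)phenol
Product: 5 [5-bromo-4-iodo-2-(2-methylbut-3-en-2-yl)phenoxy](tert-butyl)dimethylsilane
Conditions: TBSOTf, 2,6-lutidine, CH2Cl2, 0 °C
Reagents that add atoms: tert-butyldimethylsilyl trifluoromethanesulfonate, CC(C)(C)[Si](C)(C)OS(=O)(=O)C(F)(F)F
Why: O-silylation with a silyl triflate and a hindered pyridine base is the standard way to protect a phenol flanked by a tertiary alkyl group, and the resulting hindered aryl silyl ether should last until the final step.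

Step 4
Reactants: 5 [5-bromo-4-iodo-2-(2-methylbut-3-en-2-yl)phenoxy](tert-butyl)dimethylsilane; 6 prop-2-en-1-ol (allyl alcohol)
Product: 7 3-[2-bromo-4-(tert-butyldimethylsilyloxy)-5-(2-methylbut-3-en-2-yl)phenyl]propanal
Conditions: Pd(OAc)2 (5 mol %), Bu4NCl, NaHCO3, DMF, 45 °C
Reagents that add atoms: none
Why: Ligand-free Heck reaction of an aryl iodide with allyl alcohol, in which arylation at the terminal carbon, β-hydride elimination toward the carbinol carbon and enol–aldehyde tautomerisation give the 3-arylpropanal; the C–I bond reacts far faster than C–Br at this temperature, and the neopentyl-type vinyl group cannot compete with excess allyl alcohol.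

Step 5
Reactants: 2 1-bromo-3-methylbut-2-ene; 8 ethynylmagnesium bromide
Product: 9 5-methylhex-4-en-1-yne
Conditions: CuBr·SMe2 (5 mol %), THF, 0 → 40 °C
Reagents that add atoms: none
Why: Copper-catalysed coupling of an alkynyl Grignard reagent with an allylic bromide, which should occur at the unhindered CH2 terminus of the prenyl unit and give the skipped enyne.

Step 6
Reactants: 9 5-methylhex-4-en-1-yne; 7 3-[2-bromo-4-(tert-butyldimethylsilyloxy)-5-(2-methylbut-3-en-2-yl)phenyl]propanal
Product: 11 1-[2-bromo-4-(tert-butyldimethylsilyloxy)-5-(2-methylbut-3-en-2-yl)phenyl]-8-methylnon-7-en-4-yn-3-ol (racemic), via (5-methylhex-4-en-1-ynyl)lithium 10 (not isolated)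
Conditions: n-BuLi, THF, −78 °C; then 7, −78 → −20 °C; aq. NH4Cl
Reagents that add atoms: none
Why: Deprotonation of the terminal alkyne and 1,2-addition of the lithium acetylide to the aldehyde; the acetylide attacks neither the aryl bromide nor the aryl silyl ether at low temperature, and the racemic carbinol centre is removed in step 7.

Step 7
Reactants: 11 1-[2-bromo-4-(tert-butyldimethylsilyloxy)-5-(2-methylbut-3-en-2-yl)phenyl]-8-methylnon-7-en-4-yn-3-ol
Product: 12 1-[2-bromo-4-(tert-butyldimethylsilyloxy)-5-(2-methylbut-3-en-2-yl)phenyl]-8-methylnon-7-en-4-yn-3-one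
Conditions: Dess–Martin periodinane, CH2Cl2, 0 °C → rt
Reagents that add atoms: none
Why: Dess–Martin oxidation of a propargylic alcohol proceeds without base, so the doubly activated CH2 between alkyne and alkene should not isomerise to the allenyl ketone.

Step 8
Reactants: 13 1,3-dithiane; 14 5-bromo-2-methylpent-2-ene
Product: 16 2-(4-methylpent-3-en-1-yl)-1,3-dithiane, via 2-lithio-1,3-dithiane 15 (not isolated)
Conditions: n-BuLi, THF, −30 °C; then 14, −78 → 0 °C
Reagents that add atoms: none
Why: Corey–Seebach alkylation, in which the soft, weakly basic dithiane anion displaces the primary homoallylic bromide by SN2 in preference to elimination.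

Step 9
Reactants: 16 2-(4-methylpent-3-en-1-yl)-1,3-dithiane; 17 N,2-dimethoxy-N-methylacetamide
Product: 19 2-methoxy-1-[2-(4-methylpent-3-en-1-yl)-1,3-dithian-2-yl]ethan-1-one, via 2-lithio-2-(4-methylpent-3-enyl)-1,3-dithiane 18 (not isolated)
Conditions: n-BuLi, THF, −30 → −10 °C; then 17, −78 → 0 °C; aq. NH4Cl
Reagents that add atoms: none
Why: Acylation of a 2-lithio-1,3-dithiane with an N-methoxy-N-methylamide, whose chelated tetrahedral adduct survives until work-up and prevents a second addition.

Step 10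
Reactants: 19 2-methoxy-1-[2-(4-methylpent-3-en-1-yl)-1,3-dithian-2-yl]ethan-1-one
Product: 20 1-methoxy-7-methyloct-6-ene-2,3-dione
Conditions: PhI(OCOCF3)2, MeCN/H2O (9:1), 0 °C
Reagents that add atoms: water, O
Why: Oxidative dithioacetal hydrolysis with a hypervalent iodine reagent (sulfur is activated as a sulfonium ion and displaced by water), which is fast at sulfur and should leave the trisubstituted alkene untouched.

Step 11
Reactants: 20 1-methoxy-7-methyloct-6-ene-2,3-dione
Product: 21 (1Z,3Z)-2,3-bis(tert-butyldimethylsilyloxy)-1-methoxy-7-methylocta-1,3,6-triene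
Conditions: TBSOTf (2.4 equiv), Et3N, CH2Cl2, 0 °C → rt
Reagents that add atoms: tert-butyldimethylsilyl trifluoromethanesulfonate, CC(C)(C)[Si](C)(C)OS(=O)(=O)C(F)(F)F
Why: Soft enolisation and O-silylation of a 1,2-dione, each carbonyl having only one α-CH2 group, gives the 2,3-bis(silyloxy) diene; these amine/triflate conditions normally place the α-substituent cis to the silyloxy group, which is the (1Z,3Z) isomer with methoxy and the prenyl-bearing CH2 both outward.

Step 12
Reactants: 21 (1Z,3Z)-2,3-bis(tert-butyldimethylsilyloxy)-1-methoxy-7-methylocta-1,3,6-triene; 12 1-[2-bromo-4-(tert-butyldimethylsilyloxy)-5-(2-methylbut-3-en-2-yl)phenyl]-8-methylnon-7-en-4-yn-3-one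
Product: 23 1-[4,5-bis(tert-butyldimethylsilyloxy)-2,3-bis(3-methylbut-2-en-1-yl)phenyl]-3-[2-bromo-4-(tert-butyldimethylsilyloxy)-5-(2-methylbut-3-en-2-yl)phenyl]propan-1-one, via cis-6-methoxycyclohexa-1,4-diene cycloadduct 22 (not isolated)
Conditions: 21 (1.5 equiv), toluene, 120 °C, sealed tube; then DBU (0.2 equiv), rt
Reagents that add atoms: none
Why: Heating should bring the electron-rich diene 21 and the alkynone 12 together in a concerted, asynchronous [4+2] cycloaddition in which diene C4 bonds to the alkynone β-carbon (C3'–C2') and diene C1 to the α-carbon (C6'–C1'), giving the cis-3,6-disubstituted cyclohexa-1,4-diene 22. DBU then removes the C3' proton, which is γ to the ketone, and the dienolate expels methoxide from C6' (vinylogous E1cB, a net 1,4-elimination of methanol), so that ring B becomes aromatic. The closest known reaction type is the Diels–Alder benzannulation of 1-alkoxy-3-silyloxy dienes and of 2,3-bis(silyloxy) dienes with alkynyl ketones, completed by loss of alcohol. Ring B, the only ring formed, closes by an intermolecular suprafacial [4+2] cycloaddition that makes both new σ-bonds in one event. The two sp3 centres of 22 are erased on aromatisation, so no stereocentre has to be controlled. The step needs regioselectivity, which the diene secures because the C1 methoxy and C3 silyloxy groups both raise the HOMO coefficient at C4 (only the C2 silyloxy group opposes) while the alkynone has its largest LUMO coefficient at the β-carbon, and it needs an accessible s-cis conformer, which the (1Z,3Z) geometry with both terminal groups outward provides.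

Step 13
Reactants: 23 1-[4,5-bis(tert-butyldimethylsilyloxy)-2,3-bis(3-methylbut-2-en-1-yl)phenyl]-3-[2-bromo-4-(tert-butyldimethylsilyloxy)-5-(2-methylbut-3-en-2-yl)phenyl]propan-1-one
Product: 24 (1S)-1-[4,5-bis(tert-butyldimethylsilyloxy)-2,3-bis(3-methylbut-2-en-1-yl)phenyl]-3-[2-bromo-4-(tert-butyldimethylsilyloxy)-5-(2-methylbut-3-en-2-yl)phenyl]propan-1-ol
Conditions: RuCl[(S,S)-TsDPEN](p-cymene) (2 mol %), HCO2H/Et3N (5:2), EtOAc, 40 °C
Reagents that add atoms: none
Why: Asymmetric transfer hydrogenation of an aryl alkyl ketone, in which the (S,S)-ligand holds the aryl group by a CH/π contact with the η6-arene and delivers hydride to the face that gives the (S)-carbinol, the future C2; alkenes, the aryl bromide and the silyl ethers are not reduced.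

Step 14
Reactants: 24 (1S)-1-[4,5-bis(tert-butyldimethylsilyloxy)-2,3-bis(3-methylbut-2-en-1-yl)phenyl]-3-[2-bromo-4-(tert-butyldimethylsilyloxy)-5-(2-methylbut-3-en-2-yl)phenyl]propan-1-ol
Product: 25 (2S)-2-[4,5-bis(tert-butyldimethylsilyloxy)-2,3-bis(3-methylbut-2-en-1-yl)phenyl]-7-(tert-butyldimethylsilyloxy)-6-(2-methylbut-3-en-2-yl)-3,4-dihydro-2H-chromene
Conditions: Pd(OAc)2 (5 mol %), 2-(di-tert-butylphosphino)-1,1'-binaphthyl (6 mol %), Cs2CO3, toluene, 80 °C
Reagents that add atoms: none
Why: Intramolecular Buchwald–Hartwig etherification (oxidative addition of zerovalent palladium into C–Br, alkoxide binding, C–O reductive elimination driven by the bulky phosphine) closes the six-membered pyran ring at O1–C8a, and since the carbinol C–O bond is never broken the (S) configuration is retained.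

Step 15
Reactants: 25 (2S)-2-[4,5-bis(tert-butyldimethylsilyloxy)-2,3-bis(3-methylbut-2-en-1-yl)phenyl]-7-(tert-butyldimethylsilyloxy)-6-(2-methylbut-3-en-2-yl)-3,4-dihydro-2H-chromene
Product: 26 Kazinol E, 5-[(2S)-7-hydroxy-6-(2-methylbut-3-en-2-yl)-3,4-dihydro-2H-chromen-2-yl]-3,4-bis(3-methylbut-2-en-1-yl)benzene-1,2-diol
Conditions: Bu4NF, AcOH (1:1), THF, 0 °C, degassed, argon
Reagents that add atoms: none
Why: Fluoride-mediated cleavage of the three aryl silyl ethers, buffered with acetic acid so that the catechol stays protonated and is not air-oxidised, while no acid strong enough to cyclise a prenyl group onto a neighbouring phenol or to ionise the benzylic ether is present.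

**Compound list**

1 | 3-bromo-4-iodophenol | Oc1ccc(I)c(Br)c1 | starting material
2 | 1-bromo-3-methylbut-2-ene | CC(C)=CCBr | starting material
3 | 2-bromo-1-iodo-4-[(3-methylbut-2-en-1-yl)oxy]benzene | CC(C)=CCOc1ccc(I)c(Br)c1 | intermediate
4 | 5-bromo-4-iodo-2-(2-methylbut-3-en-2-yl)phenol | C=CC(C)(C)c1cc(I)c(Br)cc1O | intermediate
5 | [5-bromo-4-iodo-2-(2-methylbut-3-en-2-yl)phenoxy](tert-butyl)dimethylsilane | C=CC(C)(C)c1cc(I)c(Br)cc1O[Si](C)(C)C(C)(C)C | intermediate
6 | prop-2-en-1-ol | C=CCO | starting material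
7 | 3-[2-bromo-4-(tert-butyldimethylsilyloxy)-5-(2-methylbut-3-en-2-yl)phenyl]propanal | O=CCCc1cc(C(C)(C)C=C)c(O[Si](C)(C)C(C)(C)C)cc1Br | intermediate
8 | ethynylmagnesium bromide | C#C[Mg]Br | starting material
9 | 5-methylhex-4-en-1-yne | C#CCC=C(C)C | intermediate
10 | (5-methylhex-4-en-1-ynyl)lithium | [Li]C#CCC=C(C)C | intermediate
11 | 1-[2-bromo-4-(tert-butyldimethylsilyloxy)-5-(2-methylbut-3-en-2-yl)phenyl]-8-methylnon-7-en-4-yn-3-ol (racemic) | CC(C)=CCC#CC(O)CCc1cc(C(C)(C)C=C)c(O[Si](C)(C)C(C)(C)C)cc1Br | intermediate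
12 | 1-[2-bromo-4-(tert-butyldimethylsilyloxy)-5-(2-methylbut-3-en-2-yl)phenyl]-8-methylnon-7-en-4-yn-3-one | CC(C)=CCC#CC(=O)CCc1cc(C(C)(C)C=C)c(O[Si](C)(C)C(C)(C)C)cc1Br | intermediate
13 | 1,3-dithiane | C1CSCSC1 | starting material
14 | 5-bromo-2-methylpent-2-ene | CC(C)=CCCBr | starting material
15 | 2-lithio-1,3-dithiane | [Li]C1SCCCS1 | intermediate
16 | 2-(4-methylpent-3-en-1-yl)-1,3-dithiane | CC(C)=CCCC1SCCCS1 | intermediate
17 | N,2-dimethoxy-N-methylacetamide | COCC(=O)N(C)OC | starting material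
18 | 2-lithio-2-(4-methylpent-3-enyl)-1,3-dithiane | [Li]C1(CCC=C(C)C)SCCCS1 | intermediate
19 | 2-methoxy-1-[2-(4-methylpent-3-en-1-yl)-1,3-dithian-2-yl]ethan-1-one | COCC(=O)C1(CCC=C(C)C)SCCCS1 | intermediate
20 | 1-methoxy-7-methyloct-6-ene-2,3-dione | COCC(=O)C(=O)CCC=C(C)C | intermediate
21 | (1Z,3Z)-2,3-bis(tert-butyldimethylsilyloxy)-1-methoxy-7-methylocta-1,3,6-triene | CO/C=C(O[Si](C)(C)C(C)(C)C)/C(O[Si](C)(C)C(C)(C)C)=C/CC=C(C)C | intermediate
22 | 1-[(3,6-cis)-4,5-bis(tert-butyldimethylsilyloxy)-6-methoxy-2,3-bis(3-methylbut-2-en-1-yl)cyclohexa-1,4-dien-1-yl]-3-[2-bromo-4-(tert-butyldimethylsilyloxy)-5-(2-methylbut-3-en-2-yl)phenyl]propan-1-one (racemic, one enantiomer drawn) | CO[C@H]1C(O[Si](C)(C)C(C)(C)C)=C(O[Si](C)(C)C(C)(C)C)[C@@H](CC=C(C)C)C(CC=C(C)C)=C1C(=O)CCc1cc(C(C)(C)C=C)c(O[Si](C)(C)C(C)(C)C)cc1Br | intermediate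
23 | 1-[4,5-bis(tert-butyldimethylsilyloxy)-2,3-bis(3-methylbut-2-en-1-yl)phenyl]-3-[2-bromo-4-(tert-butyldimethylsilyloxy)-5-(2-methylbut-3-en-2-yl)phenyl]propan-1-one | CC(C)=CCc1c(CC=C(C)C)c(O[Si](C)(C)C(C)(C)C)c(O[Si](C)(C)C(C)(C)C)cc1C(=O)CCc1cc(C(C)(C)C=C)c(O[Si](C)(C)C(C)(C)C)cc1Br | intermediate
24 | (1S)-1-[4,5-bis(tert-butyldimethylsilyloxy)-2,3-bis(3-methylbut-2-en-1-yl)phenyl]-3-[2-bromo-4-(tert-butyldimethylsilyloxy)-5-(2-methylbut-3-en-2-yl)phenyl]propan-1-ol | O[C@H](c1cc(O[Si](C)(C)C(C)(C)C)c(O[Si](C)(C)C(C)(C)C)c(CC=C(C)C)c1CC=C(C)C)CCc1cc(C(C)(C)C=C)c(O[Si](C)(C)C(C)(C)C)cc1Br | intermediate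
25 | (2S)-2-[4,5-bis(tert-butyldimethylsilyloxy)-2,3-bis(3-methylbut-2-en-1-yl)phenyl]-7-(tert-butyldimethylsilyloxy)-6-(2-methylbut-3-en-2-yl)-3,4-dihydro-2H-chromene | C=CC(C)(C)c1cc2c(cc1O[Si](C)(C)C(C)(C)C)O[C@H](c1cc(O[Si](C)(C)C(C)(C)C)c(O[Si](C)(C)C(C)(C)C)c(CC=C(C)C)c1CC=C(C)C)CC2 | intermediate
26 | Kazinol E, 5-[(2S)-7-hydroxy-6-(2-methylbut-3-en-2-yl)-3,4-dihydro-2H-chromen-2-yl]-3,4-bis(3-methylbut-2-en-1-yl)benzene-1,2-diol | C=CC(C)(C)c1cc2c(cc1O)O[C@H](c1cc(O)c(O)c(CC=C(C)C)c1CC=C(C)C)CC2 | target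

**Step count and risks**

Total: 15 steps. Longest linear sequence: 10 steps (1, 2, 3, 4, 6, 7, 12, 13, 14, 15).

Most likely to fail, step 12. The tetrasubstituted diene may reach its s-cis form only slowly and the β-alkylated alkynone is a moderate dienophile. Prolonged heating could then isomerise the skipped enynone to an allenyl ketone, cleave the silyl enol ethers or erode the regiochemistry. The fallback uses a smaller and more reactive dienophile and attaches ring A afterwards; it sets out from 9 and returns at 23. Lithium acetylide 10 would be formylated with DMF to 6-methylhept-5-en-2-ynal F1. Heating F1 with diene 21 in toluene at 80 °C should give the cis-methoxycyclohexadiene carbaldehyde F2, which DBU would aromatise to 4,5-bis(tert-butyldimethylsilyloxy)-2,3-bis(3-methylbut-2-en-1-yl)benzaldehyde F3. Vinylmagnesium bromide would convert F3 into 1-[4,5-bis(tert-butyldimethylsilyloxy)-2,3-bis(3-methylbut-2-en-1-yl)phenyl]prop-2-en-1-ol F4. A Heck reaction of F4 with aryl iodide 5 (Pd(OAc)2, Bu4NCl, NaHCO3, DMF, 50 °C) should then give ketone 23 directly, because β-hydride elimination runs toward the carbinol carbon.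

Second, step 2. Bond formation may leak to the ortho carbon next to bromine. The 1,1-dimethylallyl phenol may rearrange further or cyclise to a dihydrobenzofuran (abnormal Claisen pathway), the ether may lose isoprene, and the C–I bond may not survive the temperature. The fallback rearranges a symmetrical ether, so only one ortho product is possible, and places bromine afterwards by directed metalation; it sets out from 2 and returns at 7. Prenyl bromide 2 and 4-hydroxybenzaldehyde (K2CO3, acetone) would give 4-[(3-methylbut-2-en-1-yl)oxy]benzaldehyde F5. Claisen rearrangement, with both ortho carbons equivalent and the para carbon blocked, should give 4-hydroxy-3-(2-methylbut-3-en-2-yl)benzaldehyde F6, and silylation gives 4-(tert-butyldimethylsilyloxy)-3-(2-methylbut-3-en-2-yl)benzaldehyde F7. In-situ protection of the aldehyde as its α-amino alkoxide with LiN(Me)CH2CH2NMe2, ortho-lithiation with n-BuLi at the carbon remote from the tertiary alkyl group, and quenching with BrCCl2CCl2Br would give 2-bromo-4-(tert-butyldimethylsilyloxy)-5-(2-methylbut-3-en-2-yl)benzaldehyde F8. Horner–Wadsworth–Emmons reaction (triethyl phosphonoacetate, NaH) would give ethyl (2E)-3-[2-bromo-4-(tert-butyldimethylsilyloxy)-5-(2-methylbut-3-en-2-yl)phenyl]prop-2-enoate F9. Conjugate reduction with [(Ph3P)CuH]6, which spares the isolated vinyl group and the aryl bromide, would give ethyl 3-[2-bromo-4-(tert-butyldimethylsilyloxy)-5-(2-methylbut-3-en-2-yl)phenyl]propanoate F10, and i-Bu2AlH at −78 °C would reduce F10 to aldehyde 7.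

Third, step 14. The palladium alkoxide of a benzylic secondary alcohol can undergo β-hydride elimination, which returns the ketone and removes bromine, and warm carbonate may strip aryl silyl ethers. The fallback forms O1–C2 instead of O1–C8a and therefore starts from the other alcohol enantiomer; it sets out from 23 and returns at 25. Transfer hydrogenation of 23 with RuCl[(R,R)-TsDPEN](p-cymene) would give (1R)-1-[4,5-bis(tert-butyldimethylsilyloxy)-2,3-bis(3-methylbut-2-en-1-yl)phenyl]-3-[2-bromo-4-(tert-butyldimethylsilyloxy)-5-(2-methylbut-3-en-2-yl)phenyl]propan-1-ol F11. Miyaura borylation (Pd(dppf)Cl2, bis(pinacolato)diboron, KOAc, dioxane, 80 °C) would give the corresponding (1R)-aryl pinacol boronate F12, and oxidation with NaBO3·4H2O would give the (1R)-phenol F13. Mitsunobu cyclisation of F13 (PPh3, diisopropyl azodicarboxylate, THF, 0 °C) should close the pyran ring with inversion to the (2S)-chroman 25. The weakness of this fallback is possible ionisation at the electron-rich benzylic carbon, which would lower the enantiomeric purity.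

**Further compounds**

F1 | step 12 | 6-methylhept-5-en-2-ynal | CC(C)=CCC#CC=O
F2 | step 12 | (3,6-cis)-4,5-bis(tert-butyldimethylsilyloxy)-6-methoxy-2,3-bis(3-methylbut-2-en-1-yl)cyclohexa-1,4-diene-1-carbaldehyde (racemic, one enantiomer drawn) | CO[C@H]1C(O[Si](C)(C)C(C)(C)C)=C(O[Si](C)(C)C(C)(C)C)[C@@H](CC=C(C)C)C(CC=C(C)C)=C1C=O
F3 | step 12 | 4,5-bis(tert-butyldimethylsilyloxy)-2,3-bis(3-methylbut-2-en-1-yl)benzaldehyde | CC(C)=CCc1c(CC=C(C)C)c(O[Si](C)(C)C(C)(C)C)c(O[Si](C)(C)C(C)(C)C)cc1C=O
F4 | step 12 | 1-[4,5-bis(tert-butyldimethylsilyloxy)-2,3-bis(3-methylbut-2-en-1-yl)phenyl]prop-2-en-1-ol (racemic) | CC(C)=CCc1c(CC=C(C)C)c(O[Si](C)(C)C(C)(C)C)c(O[Si](C)(C)C(C)(C)C)cc1C(O)C=C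
F5 | step 2 | 4-[(3-methylbut-2-en-1-yl)oxy]benzaldehyde | CC(C)=CCOc1ccc(C=O)cc1
F6 | step 2 | 4-hydroxy-3-(2-methylbut-3-en-2-yl)benzaldehyde | C=CC(C)(C)c1cc(C=O)ccc1O
F7 | step 2 | 4-(tert-butyldimethylsilyloxy)-3-(2-methylbut-3-en-2-yl)benzaldehyde | C=CC(C)(C)c1cc(C=O)ccc1O[Si](C)(C)C(C)(C)C
F8 | step 2 | 2-bromo-4-(tert-butyldimethylsilyloxy)-5-(2-methylbut-3-en-2-yl)benzaldehyde | C=CC(C)(C)c1cc(C=O)c(Br)cc1O[Si](C)(C)C(C)(C)C
F9 | step 2 | ethyl (2E)-3-[2-bromo-4-(tert-butyldimethylsilyloxy)-5-(2-methylbut-3-en-2-yl)phenyl]prop-2-enoate | CCOC(=O)/C=C/c1cc(C(C)(C)C=C)c(O[Si](C)(C)C(C)(C)C)cc1Br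
F10 | step 2 | ethyl 3-[2-bromo-4-(tert-butyldimethylsilyloxy)-5-(2-methylbut-3-en-2-yl)phenyl]propanoate | CCOC(=O)CCc1cc(C(C)(C)C=C)c(O[Si](C)(C)C(C)(C)C)cc1Br
F11 | step 14 | (1R)-1-[4,5-bis(tert-butyldimethylsilyloxy)-2,3-bis(3-methylbut-2-en-1-yl)phenyl]-3-[2-bromo-4-(tert-butyldimethylsilyloxy)-5-(2-methylbut-3-en-2-yl)phenyl]propan-1-ol | O[C@@H](c1cc(O[Si](C)(C)C(C)(C)C)c(O[Si](C)(C)C(C)(C)C)c(CC=C(C)C)c1CC=C(C)C)CCc1cc(C(C)(C)C=C)c(O[Si](C)(C)C(C)(C)C)cc1Br
F12 | step 14 | (1R)-1-[4,5-bis(tert-butyldimethylsilyloxy)-2,3-bis(3-methylbut-2-en-1-yl)phenyl]-3-[4-(tert-butyldimethylsilyloxy)-5-(2-methylbut-3-en-2-yl)-2-(4,4,5,5-tetramethyl-1,3,2-dioxaborolan-2-yl)phenyl]propan-1-ol | O[C@@H](c1cc(O[Si](C)(C)C(C)(C)C)c(O[Si](C)(C)C(C)(C)C)c(CC=C(C)C)c1CC=C(C)C)CCc1cc(C(C)(C)C=C)c(O[Si](C)(C)C(C)(C)C)cc1B1OC(C)(C)C(C)(C)O1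
F13 | step 14 | 2-{(3R)-3-[4,5-bis(tert-butyldimethylsilyloxy)-2,3-bis(3-methylbut-2-en-1-yl)phenyl]-3-hydroxypropyl}-5-(tert-butyldimethylsilyloxy)-4-(2-methylbut-3-en-2-yl)phenol | O[C@@H](c1cc(O[Si](C)(C)C(C)(C)C)c(O[Si](C)(C)C(C)(C)C)c(CC=C(C)C)c1CC=C(C)C)CCc1cc(C(C)(C)C=C)c(O[Si](C)(C)C(C)(C)C)cc1O
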